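Both side chains on the benzoic acid ring, at C3 and C5, contain the same unit ArCH2–CH=C(CH3)–C(O) with (E) geometry (C1'–C4' of the long chain, C1''–C4'' of the short one); the long chain is the short one with a prenyl group added at its oxygen-bearing carbon C4'. Both trisubstituted alkenes, C2'=C3' and C2''=C3'', are therefore disconnected together. In one operation a double cross-metathesis with methacrolein turns a symmetrical precursor, methyl 3,5-diallyl-4-methoxybenzoate, into a symmetrical bis-(E)-enal with both geometries and both oxidation levels in place. One formyl group is then allylated enantioselectively and extended to the prenyl carbinol, the other is reduced, and the ester is hydrolysed.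

Key step: step 3

Remark: the target stereocentre C4' is (S); single primes denote the eight-carbon chain and double primes the four-carbon chain. Reagent 10 is assumed to be available as a magnesium-salt-free solution (bought, or made beforehand from (−)-B-methoxydiisopinocampheylborane and allylmagnesium bromide).

Step 1
Reactants: 1 methyl 3,5-dibromo-4-hydroxybenzoate; 2 iodomethane
Product: 3 methyl 3,5-dibromo-4-methoxybenzoate
Conditions: MeI (1.5 equiv), K2CO3 (2 equiv), DMF, 40 °C
Reagents that add atoms: iodomethane, CI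
Why: Williamson O-methylation: the acidic 2,6-dibromophenol is deprotonated by K2CO3 and the phenoxide displaces iodide from MeI in an SN2 reaction, while the methyl ester is inert.

Step 2
Reactants: 3 methyl 3,5-dibromo-4-methoxybenzoate; 4 allylboronic acid pinacol ester
Product: 6 methyl 3,5-diallyl-4-methoxybenzoate, via mono-allyl bromide 5 (not isolated)
Conditions: 4 (3 equiv), Pd(PPh3)4 (5 mol%), CsF (4 equiv), THF, reflux
Reagents that add atoms: allylboronic acid pinacol ester, C=CCB1OC(C)(C)C(C)(C)O1
Why: Two-fold Suzuki–Miyaura allylation (oxidative addition of each C–Br bond to zerovalent palladium, fluoride-assisted transfer of allyl from boron, reductive elimination); the mild fluoride base spares the ester and the moderate temperature should limit migration of the allyl double bond.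

Step 3
Reactants: 6 methyl 3,5-diallyl-4-methoxybenzoate; 7 methacrolein
Product: 9 methyl 4-methoxy-3,5-bis[(2E)-3-methyl-4-oxobut-2-en-1-yl]benzoate, via mono-enal 8 (not isolated)
Conditions: 7 (10 equiv), second-generation Hoveyda–Grubbs catalyst RuCl2(H2IMes)(=CH-C6H4-2-OiPr) (5 mol%, two portions), 1,4-benzoquinone (10 mol%), CH2Cl2, 40 °C, argon sweep
Reagents that add atoms: methacrolein, CC(=C)C=O
Why: Each terminal allyl group of 6 enters the Chauvin cycle: the ruthenium alkylidene formed from it undergoes (2+2) cycloaddition with methacrolein, and cycloreversion of the ruthenacyclobutane releases the trisubstituted enal and a ruthenium methylidene that carries the chain on with loss of ethene. The closest known reaction type is the cross-metathesis of monosubstituted terminal alkenes, allyl arenes included, with methacrolein to give (E)-2-methylalk-2-enals. No ring is closed and no stereocentre is created; the step forms only the C2'=C3' and C2''=C3'' double bonds. The selectivity needed is cross- over homo-coupling, (E) geometry at both alkenes and no migration of the allyl double bonds into conjugation with the arene: methacrolein, an electron-poor 1,1-disubstituted alkene, hardly dimerises and is used in excess, while any homodimer of 6 is a reactive 1,2-disubstituted alkene that is drawn back into the cycle. The (E) geometry follows from the preference of the formyl group to lie trans to the benzylic CH2, and 1,4-benzoquinone traps the ruthenium hydrides that would cause isomerisation. The two arms are unhindered and held apart by the arene, so each should react independently, and ring closure between them would need a strained meta-bridged ring and is not expected.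

Step 4
Reactants: 9 methyl 4-methoxy-3,5-bis[(2E)-3-methyl-4-oxobut-2-en-1-yl]benzoate; 10 (−)-B-allyldiisopinocampheylborane (the enantiomer built from (+)-α-pinene)
Product: 12 methyl 3-[(2E,4S)-4-hydroxy-3-methylhepta-2,6-dien-1-yl]-4-methoxy-5-[(2E)-3-methyl-4-oxobut-2-en-1-yl]benzoate, via borinate ester 11 (not isolated)
Conditions: 10 (0.5 equiv per 9), Et2O, −78 °C; then 8-hydroxyquinoline, Et2O/MeOH, rt; unreacted 9 recovered and recycled
Reagents that add atoms: (−)-B-allyldiisopinocampheylborane, C=CCB([C@@H]1C[C@@H]2C[C@H]([C@H]1C)C2(C)C)[C@@H]1C[C@@H]2C[C@H]([C@H]1C)C2(C)C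
Why: Brown allylboration through a closed six-membered chair transition state, in which the isopinocampheyl groups should direct allyl to the Si face of the formyl group as they do with benzaldehyde, setting C4' as (S) because the alkenyl carbon outranks the allylic CH2; the excess of 9 should favour mono-addition, and removing boron as its 8-hydroxyquinoline chelate avoids alkaline peroxide, which would epoxidise the remaining enal.

Step 5
Reactants: 12 methyl 3-[(2E,4S)-4-hydroxy-3-methylhepta-2,6-dien-1-yl]-4-methoxy-5-[(2E)-3-methyl-4-oxobut-2-en-1-yl]benzoate; 13 2-methyl-2-butene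
Product: 14 methyl 3-[(2E,4S)-4-hydroxy-3,7-dimethylocta-2,6-dien-1-yl]-4-methoxy-5-[(2E)-3-methyl-4-oxobut-2-en-1-yl]benzoate
Conditions: 13 (large excess, co-solvent), second-generation Grubbs catalyst RuCl2(PCy3)(H2IMes)(=CHPh) (5 mol%), 1,4-benzoquinone (10 mol%), CH2Cl2, 35 °C, sealed vessel
Reagents that add atoms: 2-methyl-2-butene, CC=C(C)C
Why: Olefin cross-metathesis of the only monosubstituted alkene with 2-methyl-2-butene builds the prenyl terminus with loss of propene, while the trisubstituted C2'=C3' alkene, the electron-poor enal alkene and the C4' carbinol are not expected to react.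

Step 6
Reactants: 14 methyl 3-[(2E,4S)-4-hydroxy-3,7-dimethylocta-2,6-dien-1-yl]-4-methoxy-5-[(2E)-3-methyl-4-oxobut-2-en-1-yl]benzoate
Product: 15 methyl 3-[(2E,4S)-4-hydroxy-3,7-dimethylocta-2,6-dien-1-yl]-5-[(2E)-4-hydroxy-3-methylbut-2-en-1-yl]-4-methoxybenzoate
Conditions: NaBH4, CeCl3·7H2O, MeOH, 0 °C
Reagents that add atoms: none
Why: Luche reduction delivers hydride to the formyl carbon only (1,2-addition), giving the primary allylic alcohol with the (E) alkene and the methyl ester untouched.

Step 7
Reactants: 15 methyl 3-[(2E,4S)-4-hydroxy-3,7-dimethylocta-2,6-dien-1-yl]-5-[(2E)-4-hydroxy-3-methylbut-2-en-1-yl]-4-methoxybenzoate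
Product: 17 3-[(2E,4S)-4-hydroxy-3,7-dimethylocta-2,6-dien-1-yl]-5-[(2E)-4-hydroxy-3-methylbut-2-en-1-yl]-4-methoxybenzoic acid, via lithium carboxylate 16 (not isolated)
Conditions: LiOH·H2O (4 equiv), THF/MeOH/H2O, rt; then 1 M HCl to pH 4, 0 °C
Reagents that add atoms: lithium hydroxide, [Li+].[OH-]
Why: Saponification of the unhindered methyl benzoate by acyl–oxygen cleavage, followed by cold, mild acidification that should leave the two allylic alcohols and the C4' stereocentre unchanged.

Compound list
1 | methyl 3,5-dibromo-4-hydroxybenzoate | COC(=O)c1cc(Br)c(O)c(Br)c1 | starting material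
2 | iodomethane | CI | starting material
3 | methyl 3,5-dibromo-4-methoxybenzoate | COC(=O)c1cc(Br)c(OC)c(Br)c1 | intermediate
4 | allylboronic acid pinacol ester (2-allyl-4,4,5,5-tetramethyl-1,3,2-dioxaborolane) | C=CCB1OC(C)(C)C(C)(C)O1 | starting material
5 | methyl 3-allyl-5-bromo-4-methoxybenzoate | C=CCc1cc(C(=O)OC)cc(Br)c1OC | intermediate
6 | methyl 3,5-diallyl-4-methoxybenzoate | C=CCc1cc(C(=O)OC)cc(CC=C)c1OC | intermediate
7 | methacrolein | CC(=C)C=O | starting material
8 | methyl 3-allyl-4-methoxy-5-[(2E)-3-methyl-4-oxobut-2-en-1-yl]benzoate | C=CCc1cc(C(=O)OC)cc(C/C=C(\C)C=O)c1OC | intermediate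
9 | methyl 4-methoxy-3,5-bis[(2E)-3-methyl-4-oxobut-2-en-1-yl]benzoate | COc1c(C/C=C(\C)C=O)cc(C(=O)OC)cc1C/C=C(\C)C=O | intermediate
10 | (−)-B-allyldiisopinocampheylborane, from (+)-α-pinene | C=CCB([C@@H]1C[C@@H]2C[C@H]([C@H]1C)C2(C)C)[C@@H]1C[C@@H]2C[C@H]([C@H]1C)C2(C)C | starting material
11 | methyl 3-[(2E,4S)-4-(diisopinocampheylboranyloxy)-3-methylhepta-2,6-dien-1-yl]-4-methoxy-5-[(2E)-3-methyl-4-oxobut-2-en-1-yl]benzoate | COc1c(C/C=C(\C)C=O)cc(C(=O)OC)cc1C/C=C(\C)[C@@H](OB([C@@H]2C[C@@H]3C[C@H]([C@H]2C)C3(C)C)[C@@H]2C[C@@H]3C[C@H]([C@H]2C)C3(C)C)CC=C | intermediate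
12 | methyl 3-[(2E,4S)-4-hydroxy-3-methylhepta-2,6-dien-1-yl]-4-methoxy-5-[(2E)-3-methyl-4-oxobut-2-en-1-yl]benzoate | COc1c(C/C=C(\C)C=O)cc(C(=O)OC)cc1C/C=C(\C)[C@@H](O)CC=C | intermediate
13 | 2-methyl-2-butene | CC=C(C)C | starting material
14 | methyl 3-[(2E,4S)-4-hydroxy-3,7-dimethylocta-2,6-dien-1-yl]-4-methoxy-5-[(2E)-3-methyl-4-oxobut-2-en-1-yl]benzoate | COc1c(C/C=C(\C)C=O)cc(C(=O)OC)cc1C/C=C(\C)[C@@H](O)CC=C(C)C | intermediate
15 | methyl 3-[(2E,4S)-4-hydroxy-3,7-dimethylocta-2,6-dien-1-yl]-5-[(2E)-4-hydroxy-3-methylbut-2-en-1-yl]-4-methoxybenzoate | COc1c(C/C=C(\C)CO)cc(C(=O)OC)cc1C/C=C(\C)[C@@H](O)CC=C(C)C | intermediate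
16 | lithium 3-[(2E,4S)-4-hydroxy-3,7-dimethylocta-2,6-dien-1-yl]-5-[(2E)-4-hydroxy-3-methylbut-2-en-1-yl]-4-methoxybenzoate | COc1c(C/C=C(\C)CO)cc(C(=O)[O-])cc1C/C=C(\C)[C@@H](O)CC=C(C)C.[Li+] | intermediate
17 | 3-[(2E,4S)-4-hydroxy-3,7-dimethylocta-2,6-dien-1-yl]-5-[(2E)-4-hydroxy-3-methylbut-2-en-1-yl]-4-methoxybenzoic acid | COc1c(C/C=C(\C)CO)cc(C(=O)O)cc1C/C=C(\C)[C@@H](O)CC=C(C)C | target

Total step count: 7
Longest linear sequence: 7 steps (1 to 17)

Steps most likely to fail

Step 3. The second arm may stop reacting once the catalyst has decayed, ruthenium hydride may shift the allyl double bonds into conjugation with the ring, and the geometry may erode on long exposure. The fallback sets out from 6 and comes back at 9. Both vinyl groups of 6 are cleaved with ozone (CH2Cl2, −78 °C, then Me2S) to the dialdehyde methyl 4-methoxy-3,5-bis(2-oxoethyl)benzoate F1. F1 is then olefinated twice with the stabilised ylide 2-(triphenylphosphoranylidene)propanal (toluene, 80 °C), a Wittig reaction known to give (E)-2-methyl-2-enals, so that 9 is reached without metathesis.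

Step 4. Addition may occur at both formyl groups, facial discrimination may be insufficient, and material may be lost when the boron residue is removed. The fallback sets out from 9 and comes back at 15, replacing asymmetric allylation by asymmetric ketone reduction. Barbier mono-allylation of 9 in excess (allyl bromide, Zn dust, THF/aqueous NH4Cl, 0 °C) gives racemic methyl 3-[(2E)-4-hydroxy-3-methylhepta-2,6-dien-1-yl]-4-methoxy-5-[(2E)-3-methyl-4-oxobut-2-en-1-yl]benzoate F2. Oxidation with activated MnO2 (CH2Cl2, rt) gives the keto aldehyde methyl 4-methoxy-3-[(2E)-3-methyl-4-oxohepta-2,6-dien-1-yl]-5-[(2E)-3-methyl-4-oxobut-2-en-1-yl]benzoate F3. Corey–Bakshi–Shibata reduction with (R)-2-methyl-CBS-oxazaborolidine and catecholborane (toluene, −78 to −20 °C) should give the (S)-carbinol, the alkenyl group acting as the large substituent, and reduce the formyl group in the same operation. The product is the diol methyl 3-[(2E,4S)-4-hydroxy-3-methylhepta-2,6-dien-1-yl]-5-[(2E)-4-hydroxy-3-methylbut-2-en-1-yl]-4-methoxybenzoate F4. Cross-metathesis of F4 with 13 under the conditions of step 5 then gives 15.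

Step 5. Turnover may be slow at a vinyl group next to a free carbinol, the ethylidene instead of the isopropylidene unit may be transferred, and hydride-induced isomerisation may turn the allylic alcohol into a ketone. The fallback sets out from 9 and comes back at 15, bringing in the prenyl group as a nucleophile so that no second metathesis is needed. Prenylbarium chloride (prenyl chloride, activated barium from BaI2 and lithium biphenylide, THF, −78 °C) is known to add to aldehydes at its unsubstituted carbon. With 9 in excess it should convert one formyl group into racemic methyl 3-[(2E)-4-hydroxy-3,7-dimethylocta-2,6-dien-1-yl]-4-methoxy-5-[(2E)-3-methyl-4-oxobut-2-en-1-yl]benzoate F5. MnO2 oxidation gives the keto aldehyde methyl 3-[(2E)-3,7-dimethyl-4-oxoocta-2,6-dien-1-yl]-4-methoxy-5-[(2E)-3-methyl-4-oxobut-2-en-1-yl]benzoate F6. The same (R)-2-methyl-CBS-oxazaborolidine/catecholborane reduction should set C4' as (S) and reduce the formyl group, giving 15 directly.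

Further compounds
F1 | step 3 | methyl 4-methoxy-3,5-bis(2-oxoethyl)benzoate | COC(=O)c1cc(CC=O)c(OC)c(CC=O)c1
F2 | step 4 | racemic methyl 3-[(2E)-4-hydroxy-3-methylhepta-2,6-dien-1-yl]-4-methoxy-5-[(2E)-3-methyl-4-oxobut-2-en-1-yl]benzoate | COc1c(C/C=C(\C)C=O)cc(C(=O)OC)cc1C/C=C(\C)C(O)CC=C
F3 | step 4 | methyl 4-methoxy-3-[(2E)-3-methyl-4-oxohepta-2,6-dien-1-yl]-5-[(2E)-3-methyl-4-oxobut-2-en-1-yl]benzoate | COc1c(C/C=C(\C)C=O)cc(C(=O)OC)cc1C/C=C(\C)C(=O)CC=C
F4 | step 4 | methyl 3-[(2E,4S)-4-hydroxy-3-methylhepta-2,6-dien-1-yl]-5-[(2E)-4-hydroxy-3-methylbut-2-en-1-yl]-4-methoxybenzoate | COc1c(C/C=C(\C)CO)cc(C(=O)OC)cc1C/C=C(\C)[C@@H](O)CC=C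
F5 | step 5 | racemic methyl 3-[(2E)-4-hydroxy-3,7-dimethylocta-2,6-dien-1-yl]-4-methoxy-5-[(2E)-3-methyl-4-oxobut-2-en-1-yl]benzoate | COc1c(C/C=C(\C)C=O)cc(C(=O)OC)cc1C/C=C(\C)C(O)CC=C(C)C
F6 | step 5 | methyl 3-[(2E)-3,7-dimethyl-4-oxoocta-2,6-dien-1-yl]-4-methoxy-5-[(2E)-3-methyl-4-oxobut-2-en-1-yl]benzoate | COc1c(C/C=C(\C)C=O)cc(C(=O)OC)cc1C/C=C(\C)C(=O)CC=C(C)C
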